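The earlier runs and the new flask were computed from invented constants; noise was put on by code.

X comes slowly: in birch X reads 0% at 0.667 h, while E is going into solution, and 22% at 12.0 h.

| setting | birch | cedar | alpha | eta |
|---|---|---|---|---|
| E | 0.20 M | 0.20 M | 0.20 M | 0.20 M |
| Q | 0.076 M | 0.16 M | 0.200 M | 0.140 M |
| temperature | 58 °C | 74 °C |  |  |
| remark | run made earlier | run made earlier | at 50 °C throughout | at 80 °C until 2.5 h, from then on at 50 °C |
| time |  |  | 5.0 h | 5.0 h |

| run | time / h | X / % | E / % |
|---|---|---|---|
| birch | 0.667 | 0 | 59 |
| birch | 2.50 | 8 | 41 |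
| birch | 4.00 | 9 | 35 |
| birch | 6.00 | 12 | 33 |
| birch | 8.00 | 16 | 30 |
| birch | 12.0 | 22 | 24 |
| birch | 15.0 | 23 | 20 |
| cedar | 0.250 | 0 | 82 |
| cedar | 0.833 | 6 | 52 |
| cedar | 1.33 | 14 | 43 |
| cedar | 2.00 | 23 | 33 |
| cedar | 3.00 | 29 | 18 |
| cedar | 4.00 | 33 | 12 |
| cedar | 5.00 | 37 | 9 |

(scatter of a reading: 2 percentage points)

- at the start none of E is in solution
- what has only dissolved of E counts as not reacted
- a reading or a percentage of X counts all its forms, free or not

- the flask that ends with the higher amount of X, in percent of the E charged, or "neither" when 2 percentage points or less lies between them (alpha / eta / neither)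
- final X, as a percentage of the E charged, in alpha
- final X, as a percentage of the E charged, in eta

In cedar at 4.00 h about half of the charge reads as neither E nor X, and in birch at 12.0 h also half. We take that part as dissolved E, a steady supply, so that Q goes pseudo-first-order. We follow one molecule of Q, starting the clock at 0.667 h. After N lifetimes its chance of having reached X is one minus exp(−N), and X is that chance times the Q charged per E.

Birch gives a pace of 0.0763 /h, and cedar at 2.00 h gives 0.254 /h. The same factor per degree then gives 0.0418 /h at 50 °C and 0.399 /h at 80 °C.

Alpha gets N = 0.181, hence 16.6%. Eta gets N = 0.837, this clock number being pace times hours past the dead time, summed over both temperatures. Hence 39.7%.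

Is one number enough? Cedar at 4.00 h has N = 0.848, which predicts 45.7%, but it reads 33%. So for cedar one number is not enough, and we take it that Q also leaves by another road. Cedar's reading over its prediction, a ratio of 0.722 at nearly eta's clock number, carried over as an estimate, brings eta to 28.6%. Birch at 15.0 h predicts 25.3% and reads 23%, a gap near the scatter of 2 percentage points, so we leave alpha, cooler than birch, uncorrected. We therefore expect eta to end higher than alpha.

The forecast, lower than our 28.6% for eta, says eta, with 17% for alpha and 25% for eta: “So Q is also being lost”.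

The flask gives 16.0% in alpha and 28.9% in eta, so eta ends ahead.

    E ⇌ D, rate k1*(cs1 - [D]) while solid is left; crystals form when [D] > cs1 (solubility = 0.110 M, k = 1.99 /h)
    D + Q → X (k = 3.22 /M/h, Ea = 66.0 kJ/mol)
    2 D → Z (k = 0.0969 /M/h, Ea = 88.0 kJ/mol)
    L ⇌ X, rate k4*(cs4 - [X]) while solid is left; crystals form when [X] > cs4 (solubility = 36.0 mM, k = 53.2 /h)
    2 Q → G (k = 0.815 /M/h, Ea = 68.0 kJ/mol)
    (constants at 80 °C)

Uncorrected, eta's clock number of 0.837 promised 39.7%, against the 28.9% it holds. At 0.664 h in eta, Q was going to X 1.3 times as fast as into G. The same eta flask charged with 0.035 M of Q has the same clock number, which promises 9.92%, and that flask holds 8.96%.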